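**Strategy.** Everything rests on disconnecting the C1–C9 bond of the target: the lactone carbonyl C9 is handled as the ketone of a cyclohexanone (ring C9–C5–C6–C7–C8–C1), on whose chair the C5, C7 and C8 centres are set. In the key step the tertiary C3 hydroxyl of an α-hydroxy ketone side chain on C5 adds to C9 and expels C1 as an isobutyryl enol, so one Sc(OTf)3-catalysed operation opens the carbocycle and closes the five-membered keto lactone (C5, C9, O, C3, C4). The feature used is the chain C5–C6–C7–C8–C1, both ends of which bear carbonyl carbons. The precursor is a 2-isobutyrylcyclohexanone carrying that side chain on quaternary C5.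

Key step: step 15

Atom labels (target): C1 = CH carrying the isobutyryl group; C2, C4 = ketones of the eight-membered ring; C3 = oxygen-bearing prenylated carbon between them; C5 = prenylated bridgehead; C6 = CH2; C7 = prenylated CH; C8 = carbon with methyl and homoprenyl; C9 = lactone carbonyl. Prenyl = 3-methylbut-2-en-1-yl; homoprenyl = 4-methylpent-3-en-1-yl.

Remark 1: C1 of the target lies between two ketones and is configurationally labile; the drawn configuration is taken to be the thermodynamically preferred one, reached through the enol after the last oxidation.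

Remark 2: 5-methylhex-4-enal is taken as a catalogue aldehyde.

**Route**

Step 1
Reactants: 1 2-methylidenepropane-1,3-diol
Product: 2 2-({[tert-butyl(dimethyl)silyl]oxy}methyl)prop-2-en-1-ol
Conditions: NaH (1.0 equiv), THF, 0 °C; then TBSCl (1.0 equiv), 0 °C to rt
Reagents that add atoms: tert-butyl(chloro)dimethylsilane (TBSCl), CC(C)(C)[Si](C)(C)Cl
Why: O-silylation of the monosodium alkoxide of a symmetrical diol should stop at the mono-ether because only one alkoxide is generated; no stereocentre is formed.

Step 2
Reactants: 2 2-({[tert-butyl(dimethyl)silyl]oxy}methyl)prop-2-en-1-ol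
Product: 3 [(2S)-2-({[tert-butyl(dimethyl)silyl]oxy}methyl)oxiran-2-yl]methanol
Conditions: Ti(Oi-Pr)4 (10 mol %), L-(+)-diethyl tartrate (12 mol %), t-BuOOH, 4 Å molecular sieves, CH2Cl2, −20 °C
Reagents that add atoms: tert-butyl hydroperoxide, CC(C)(C)OO
Why: Katsuki–Sharpless asymmetric epoxidation of a 2-substituted allylic alcohol, in which the catalyst formed from Ti(Oi-Pr)4 and L-(+)-diethyl tartrate delivers oxygen to one enantiotopic face of the alkene and thereby sets the future C3 centre.

Step 3
Reactants: 3 [(2S)-2-({[tert-butyl(dimethyl)silyl]oxy}methyl)oxiran-2-yl]methanol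
Product: 4 (2R)-2-({[tert-butyl(dimethyl)silyl]oxy}methyl)-5-methylhex-4-ene-1,2-diol
Conditions: Me2C=CHMgBr (2.5 equiv), CuI (10 mol %), THF, −40 to −20 °C; aq NH4Cl at −20 °C
Reagents that add atoms: (2-methylprop-1-en-1-yl)magnesium bromide, CC(C)=C[Mg]Br
Why: CuI-catalysed Grignard opening of the epoxide at its CH2 carbon (SN2) builds the prenyl group and frees the tertiary hydroxyl without breaking a bond at the stereocentre, the low temperature being chosen to prevent silyl migration between the two primary oxygens.

Step 4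
Reactants: 4 (2R)-2-({[tert-butyl(dimethyl)silyl]oxy}methyl)-5-methylhex-4-ene-1,2-diol
Product: 5 (2S)-2-({[tert-butyl(dimethyl)silyl]oxy}methyl)-2-hydroxy-5-methylhex-4-enal
Conditions: IBX (2-iodoxybenzoic acid, 1.5 equiv), DMSO, rt
Reagents that add atoms: none
Why: IBX oxidation converts the primary hydroxyl of the 1,2-diol into the aldehyde without cleaving the glycol C–C bond, cannot oxidise the tertiary hydroxyl, and the stereocentre has no hydrogen through which it could epimerise.

Step 5
Reactants: 5 (2S)-2-({[tert-butyl(dimethyl)silyl]oxy}methyl)-2-hydroxy-5-methylhex-4-enal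
Product: 6 (2S)-2-({[tert-butyl(dimethyl)silyl]oxy}methyl)-5-methyl-2-[(triethylsilyl)oxy]hex-4-enal
Conditions: TESOTf, 2,6-lutidine, CH2Cl2, −78 °C
Reagents that add atoms: triethylsilyl trifluoromethanesulfonate (TESOTf), CC[Si](CC)(CC)OS(=O)(=O)C(F)(F)F
Why: Silylation of a hindered tertiary alcohol with a silyl triflate and a hindered pyridine base is standard, and the aldehyde has no α-hydrogen and cannot enolise.

Step 6
Reactants: 7 5-methylhex-4-enal; 8 but-3-en-2-one
Product: 10 (4R)-4-(3-methylbut-2-en-1-yl)cyclohex-2-en-1-one, via keto aldehyde 9 (not isolated)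
Conditions: (R)-2-[methoxy(diphenyl)methyl]pyrrolidine (5 mol %), ethyl 3,4-dihydroxybenzoate (20 mol %), neat, 4 °C; then LiOH, i-PrOH, rt
Reagents that add atoms: none
Why: Enamine-catalysed Michael addition, in which the diarylmethyl group of the (R)-pyrrolidine shields one face of the E-enamine and so sets the future C7 centre, followed by intramolecular aldol condensation (Robinson-type annulation).

Step 7
Reactants: 10 (4R)-4-(3-methylbut-2-en-1-yl)cyclohex-2-en-1-one
Product: 12 (4R)-3-methyl-4-(3-methylbut-2-en-1-yl)cyclohex-2-en-1-one, via lithium enolate 11 (not isolated)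
Conditions: Me2CuLi (from MeLi and CuI), Et2O, −78 to −20 °C; then PhS(Cl)=N-t-Bu, THF, −78 °C; aq NH4Cl
Reagents that add atoms: lithium dimethylcuprate (Me2CuLi), [Li+].C[Cu-]C
Why: Cuprate conjugate addition places the methyl group on the future C8, and the enolate is dehydrogenated in the same flask by the sulfinimidoyl chloride (Mukaiyama dehydrogenation), which restores the enone and erases the transient methyl-bearing centre while the γ-centre C7 is untouched.

Step 8
Reactants: 12 (4R)-3-methyl-4-(3-methylbut-2-en-1-yl)cyclohex-2-en-1-one; 13 5-bromo-2-methylpent-2-ene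
Product: 15 (3S,4R)-3-methyl-4-(3-methylbut-2-en-1-yl)-3-(4-methylpent-3-en-1-yl)cyclohexan-1-one, via silyl enol ether 14 (not isolated)
Conditions: 13, Mg, THF; then CuBr·SMe2 (10 mol %), TMSCl, 12, THF, −78 to −40 °C; 1 M HCl work-up
Reagents that add atoms: none
Why: CuBr·SMe2-catalysed Grignard conjugate addition accelerated by TMSCl, in which the homoprenyl group enters C8 axially on the face opposite the neighbouring C7 prenyl group (held pseudoaxial by allylic strain with the C8 methyl), so the quaternary centre forms with homoprenyl trans to prenyl.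

Step 9
Reactants: 15 (3S,4R)-3-methyl-4-(3-methylbut-2-en-1-yl)-3-(4-methylpent-3-en-1-yl)cyclohexan-1-one
Product: 17 (4S,5S)-5-methyl-2-methylidene-4-(3-methylbut-2-en-1-yl)-5-(4-methylpent-3-en-1-yl)cyclohexan-1-one, via Mannich base 16 (not isolated)
Conditions: LiN(i-Pr)2, THF, −78 °C; Me2N=CH2+ I−, −78 °C to rt; then MeI, CH2Cl2, rt; aq NaHCO3
Reagents that add atoms: N,N-dimethylmethyleneiminium iodide, C=[N+](C)C.[I-]
Why: Kinetic deprotonation occurs at C5, the methylene remote from quaternary C8, and Mannich reaction followed by N-methylation and elimination (Mannich methylenation) gives the exocyclic enone, the centre formed in between being destroyed.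

Step 10
Reactants: 17 (4S,5S)-5-methyl-2-methylidene-4-(3-methylbut-2-en-1-yl)-5-(4-methylpent-3-en-1-yl)cyclohexan-1-one; 6 (2S)-2-({[tert-butyl(dimethyl)silyl]oxy}methyl)-5-methyl-2-[(triethylsilyl)oxy]hex-4-enal
Product: 19 C5 aldol adduct (C4 carbinol), via magnesium enolate 18 (not isolated)
Conditions: Me2C=CHMgBr (1.1 equiv), CuBr·SMe2 (10 mol %), THF, −78 °C; then 6, −78 °C; aq NH4Cl at −78 °C
Reagents that add atoms: (2-methylprop-1-en-1-yl)magnesium bromide, CC(C)=C[Mg]Br
Why: CuBr·SMe2-catalysed conjugate addition to the unhindered exocyclic enone completes the C5 prenyl group and generates the tetrasubstituted C5 enolate regiospecifically, and its aldol addition to 6 should occur axially through a chair-like transition state on the ring face opposite the equatorial C7 prenyl group (conjugate addition–aldol sequence), so quaternary C5 carries the new chain trans to the C7 prenyl; the C4 carbinol centre is inconsequential.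

Step 11
Reactants: 19 C5 aldol adduct (C4 carbinol)
Product: 20 C9/C4 diketone with C3–OTES
Conditions: Dess–Martin periodinane (DMP), NaHCO3, CH2Cl2, 0 °C to rt
Reagents that add atoms: none
Why: Dess–Martin oxidation of a hindered β-hydroxy ketone to the 1,3-diketone under buffered conditions; C5 and C3 are quaternary, so no centre can epimerise.

Step 12
Reactants: 20 C9/C4 diketone with C3–OTES; 21 2-methylpropanal
Product: 23 C1 aldol adduct, via lithium enolate 22 (not isolated)
Conditions: LiN(i-Pr)2, THF, −78 °C; then 21, −78 °C; aq NH4Cl at −78 °C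
Reagents that add atoms: none
Why: The C9 ketone has α-hydrogens only at C1 (C5 and C3 are quaternary), so a single enolate forms and its aldol addition to the aldehyde installs the isobutyryl carbons; both new centres disappear in step 13, and the cold quench keeps the aldolate from attacking the C4 ketone.

Step 13
Reactants: 23 C1 aldol adduct
Product: 24 2-isobutyrylcyclohexanone with C3–OTES (ring enol)
Conditions: Dess–Martin periodinane (DMP), NaHCO3, CH2Cl2, 0 °C to rt
Reagents that add atoms: none
Why: Dess–Martin oxidation of the β-hydroxy ketone gives the β-diketone, whose enolisation removes the C1 and carbinol centres.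

Step 14
Reactants: 24 2-isobutyrylcyclohexanone with C3–OTES (ring enol)
Product: 25 key-step precursor with free C3 hydroxyl (ring enol)
Conditions: HF·pyridine, pyridine, THF, 0 °C
Reagents that add atoms: none
Why: Buffered fluoride cleavage at low temperature should remove the triethylsilyl ether, which is intrinsically far more labile than a tert-butyldimethylsilyl ether, and spare the neopentyl-type primary tert-butyldimethylsilyl ether (selective desilylation).

Step 15
Reactants: 25 key-step precursor with free C3 hydroxyl (ring enol)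
Product: 27 cis-3,5-disubstituted furan-2,4-dione with C2–OTBS, via hemiketal 26 (not isolated)
Conditions: Sc(OTf)3 (10 mol %), 2,6-di-tert-butyl-4-methylpyridine (20 mol %), MeCN, rt to 40 °C
Reagents that add atoms: none
Why: Trivalent scandium binds the two carbonyl oxygens of the diketo tautomer and activates ring ketone C9, the tertiary C3 hydroxyl adds to it to give the cis-fused hemiketal 26, and collapse of 26 breaks C9–C1 with the electrons flowing into the scandium-bound isobutyryl carbonyl, after which protonation of the released enol at C1 gives the isopropyl ketone. The closest known reaction type is the Lewis-acid-catalysed retro-Claisen cleavage of 1,3-diketones by alcohols, here run intramolecularly. The five-membered keto lactone (C5, C9, O, C3, C4) closes by 5-exo-trig addition of oxygen to the C9 carbonyl. No stereocentre is created: C5 is already quaternary with both acyl groups in place, C7 and C8 are remote from the reacting bonds, and C1 becomes a methylene. The step needs cleavage of C9–C1 and not C9–C5; this is secured because the exocyclic isobutyryl carbonyl can rotate into overlap with the breaking bond, whereas the C9–C5 bond lies in the new five-membered ring close to the nodal plane of the C4 carbonyl, and because the alternative would give a nine-membered lactone. Enolate-forming base is excluded so that no C1 enolate can re-close the six-membered ring by Claisen condensation; the hindered pyridine only scavenges triflic acid and so protects the four prenyl groups, the homoprenyl group and the silyl ether.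

Step 16
Reactants: 27 cis-3,5-disubstituted furan-2,4-dione with C2–OTBS
Product: 29 C1 α-bromo ketone, via silyl enol ether 28 (not isolated)
Conditions: LiN(i-Pr)2, TMSCl (in situ quench), THF, −78 °C; then NBS, THF, −78 to 0 °C
Reagents that add atoms: N-bromosuccinimide (NBS), O=C1CCC(=O)N1Br
Why: Kinetic deprotonation in the presence of TMSCl traps the less substituted C1 enolate as its silyl enol ether before it can attack the lactone carbonyl, and the enol ether reacts with NBS faster than the trisubstituted alkenes (α-bromination of a silyl enol ether); the C1 configuration is immaterial.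

Step 17
Reactants: 29 C1 α-bromo ketone
Product: 30 primary alcohol at C2
Conditions: HF·pyridine, THF, 0 °C to rt
Reagents that add atoms: none
Why: Fluoride desilylation under acidic, non-nucleophilic conditions should leave the β-keto lactone and the bromide intact and minimise acyl migration to the new hydroxyl.

Step 18
Reactants: 30 primary alcohol at C2
Product: 31 C2 aldehyde
Conditions: Dess–Martin periodinane (DMP), NaHCO3, CH2Cl2, 0 °C
Reagents that add atoms: none
Why: Dess–Martin oxidation of the primary alcohol; C3 is quaternary, so the aldehyde can neither enolise nor epimerise.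

Step 19
Reactants: 31 C2 aldehyde
Product: 33 bicyclic β-hydroxy ketone (eight-membered ring closed), via samarium enolate 32 (not isolated)
Conditions: SmI2 (2.2 equiv), THF, −78 °C, high dilution; aq NH4Cl at −78 °C
Reagents that add atoms: none
Why: Divalent samarium reduces the α-bromo ketone to a samarium enolate that adds to the aldehyde held cis to it on the lactone ring (intramolecular SmI2-mediated Reformatsky-type aldol), forming C1–C2 and the eight-membered ring; the C2 carbinol is oxidised next and C1 is set thermodynamically in step 20.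

Step 20
Reactants: 33 bicyclic β-hydroxy ketone (eight-membered ring closed)
Product: 34 CNP0121153.1
Conditions: Dess–Martin periodinane (DMP), NaHCO3, CH2Cl2, rt; then equilibration on silica gel
Reagents that add atoms: none
Why: Dess–Martin oxidation of the β-hydroxy ketone gives the 1,3-diketone, whose acidic C1–H should equilibrate through the enol to the more stable configuration, taken to be that of the target.

**Compound list**

1 | 2-methylidenepropane-1,3-diol | C=C(CO)CO | starting material
2 | 2-({[tert-butyl(dimethyl)silyl]oxy}methyl)prop-2-en-1-ol | C=C(CO)CO[Si](C)(C)C(C)(C)C | intermediate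
3 | [(2S)-2-({[tert-butyl(dimethyl)silyl]oxy}methyl)oxiran-2-yl]methanol | OC[C@]1(CO1)CO[Si](C)(C)C(C)(C)C | intermediate
4 | (2R)-2-({[tert-butyl(dimethyl)silyl]oxy}methyl)-5-methylhex-4-ene-1,2-diol | OC[C@](O)(CC=C(C)C)CO[Si](C)(C)C(C)(C)C | intermediate
5 | (2S)-2-({[tert-butyl(dimethyl)silyl]oxy}methyl)-2-hydroxy-5-methylhex-4-enal | O=C[C@](O)(CC=C(C)C)CO[Si](C)(C)C(C)(C)C | intermediate
6 | (2S)-2-({[tert-butyl(dimethyl)silyl]oxy}methyl)-5-methyl-2-[(triethylsilyl)oxy]hex-4-enal | O=C[C@](O[Si](CC)(CC)CC)(CC=C(C)C)CO[Si](C)(C)C(C)(C)C | intermediate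
7 | 5-methylhex-4-enal | CC(C)=CCCC=O | starting material
8 | but-3-en-2-one | CC(=O)C=C | starting material
9 | (2R)-2-(3-methylbut-2-en-1-yl)-5-oxohexanal (not isolated) | CC(=O)CC[C@H](CC=C(C)C)C=O | intermediate
10 | (4R)-4-(3-methylbut-2-en-1-yl)cyclohex-2-en-1-one | O=C1CC[C@H](CC=C(C)C)C=C1 | intermediate
11 | lithium (3R,4R)-3-methyl-4-(3-methylbut-2-en-1-yl)cyclohex-1-en-1-olate, methyl trans to prenyl (not isolated) | [Li]OC1=C[C@H](C)[C@@H](CC=C(C)C)CC1 | intermediate
12 | (4R)-3-methyl-4-(3-methylbut-2-en-1-yl)cyclohex-2-en-1-one | CC1=CC(=O)CC[C@@H]1CC=C(C)C | intermediate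
13 | 5-bromo-2-methylpent-2-ene | CC(C)=CCCBr | starting material
14 | trimethyl{[(3R,4R)-3-methyl-4-(3-methylbut-2-en-1-yl)-3-(4-methylpent-3-en-1-yl)cyclohex-1-en-1-yl]oxy}silane (not isolated) | CC(C)=CCC[C@]1(C)[C@@H](CC=C(C)C)CCC(O[Si](C)(C)C)=C1 | intermediate
15 | (3S,4R)-3-methyl-4-(3-methylbut-2-en-1-yl)-3-(4-methylpent-3-en-1-yl)cyclohexan-1-one (homoprenyl trans to prenyl) | CC(C)=CCC[C@]1(C)[C@@H](CC=C(C)C)CCC(=O)C1 | intermediate
16 | (4S,5S)-2-[(dimethylamino)methyl]-5-methyl-4-(3-methylbut-2-en-1-yl)-5-(4-methylpent-3-en-1-yl)cyclohexan-1-one, epimers at C2 (not isolated) | CC(C)=CCC[C@]1(C)[C@@H](CC=C(C)C)CC(CN(C)C)C(=O)C1 | intermediate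
17 | (4S,5S)-5-methyl-2-methylidene-4-(3-methylbut-2-en-1-yl)-5-(4-methylpent-3-en-1-yl)cyclohexan-1-one | CC(C)=CCC[C@]1(C)[C@@H](CC=C(C)C)CC(=C)C(=O)C1 | intermediate
18 | bromomagnesium enolate of the C5-prenylated ketone, C9(OMgBr)=C5 (not isolated) | CC(C)=CCC[C@]1(C)[C@@H](CC=C(C)C)CC(CC=C(C)C)=C(O[Mg]Br)C1 | intermediate
19 | cyclohexanone (C9 ketone, C1 = CH2) with quaternary C5 carrying prenyl (cis to the C7 prenyl) and the chain CH(OH)–C3(OTES)(prenyl)–CH2OTBS (trans to the C7 prenyl); C8 as in 15; C3 S; C4 carbinol epimers | CC(C)=CCC[C@]1(C)[C@@H](CC=C(C)C)C[C@@](CC=C(C)C)(C(=O)C1)C(O)[C@](O[Si](CC)(CC)CC)(CC=C(C)C)CO[Si](C)(C)C(C)(C)C | intermediate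
20 | as 19 with C4 oxidised to the ketone (C9/C4 1,3-diketone, C3–OTES, C2–OTBS) | CC(C)=CCC[C@]1(C)[C@@H](CC=C(C)C)C[C@@](CC=C(C)C)(C(=O)C1)C(=O)[C@](O[Si](CC)(CC)CC)(CC=C(C)C)CO[Si](C)(C)C(C)(C)C | intermediate
21 | 2-methylpropanal (isobutyraldehyde) | CC(C)C=O | starting material
22 | lithium C9=C1 enolate of 20 (not isolated) | CC(C)=CCC[C@]1(C)[C@@H](CC=C(C)C)C[C@@](CC=C(C)C)(C(O[Li])=C1)C(=O)[C@](O[Si](CC)(CC)CC)(CC=C(C)C)CO[Si](C)(C)C(C)(C)C | intermediate
23 | as 20 with C1 carrying CH(OH)CH(CH3)2; epimers at C1 and the carbinol carbon | CC(C)=CCC[C@]1(C)[C@@H](CC=C(C)C)C[C@@](CC=C(C)C)(C(=O)C1C(O)C(C)C)C(=O)[C@](O[Si](CC)(CC)CC)(CC=C(C)C)CO[Si](C)(C)C(C)(C)C | intermediate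
24 | 2-isobutyrylcyclohexanone (ring enol) with the C3–OTES, C2–OTBS α-silyloxy ketone chain on C5 | CC(C)=CCC[C@]1(C)[C@@H](CC=C(C)C)C[C@@](CC=C(C)C)(C(O)=C1C(=O)C(C)C)C(=O)[C@](O[Si](CC)(CC)CC)(CC=C(C)C)CO[Si](C)(C)C(C)(C)C | intermediate
25 | key-step precursor: 2-isobutyrylcyclohexanone (ring enol) with the α-hydroxy ketone chain C4(=O)–C3(OH)(prenyl)–CH2OTBS on quaternary C5; C5 and C7 prenyls cis, homoprenyl trans to the C7 prenyl, C3 S | CC(C)=CCC[C@]1(C)[C@@H](CC=C(C)C)C[C@@](CC=C(C)C)(C(O)=C1C(=O)C(C)C)C(=O)[C@](O)(CC=C(C)C)CO[Si](C)(C)C(C)(C)C | intermediate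
26 | cis-fused hemiketal from addition of the C3 hydroxyl to C9 (not isolated; C1 epimers) | CC(C)=CCC[C@]1(C)[C@@H](CC=C(C)C)C[C@]2(CC=C(C)C)C(=O)[C@](CC=C(C)C)(CO[Si](C)(C)C(C)(C)C)O[C@]2(O)C1C(=O)C(C)C | intermediate
27 | key-step product: cis-3,5-disubstituted furan-2,4-dione; C5 carries prenyl and the chain C6–C7(prenyl)–C8(Me)(homoprenyl)–C1H2–C(=O)CH(CH3)2, C3 carries prenyl and CH2OTBS | CC(C)=CCC[C@@](C)(CC(=O)C(C)C)[C@@H](CC=C(C)C)C[C@@]1(CC=C(C)C)C(=O)O[C@@](CC=C(C)C)(CO[Si](C)(C)C(C)(C)C)C1=O | intermediate
28 | trimethylsilyl enol ether of 27 at C1 (not isolated; E/Z mixture) | CC(C)=CCC[C@@](C)(C=C(O[Si](C)(C)C)C(C)C)[C@@H](CC=C(C)C)C[C@@]1(CC=C(C)C)C(=O)O[C@@](CC=C(C)C)(CO[Si](C)(C)C(C)(C)C)C1=O | intermediate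
29 | as 27 with bromine on C1 (C1 epimers) | CC(C)=CCC[C@@](C)(C(Br)C(=O)C(C)C)[C@@H](CC=C(C)C)C[C@@]1(CC=C(C)C)C(=O)O[C@@](CC=C(C)C)(CO[Si](C)(C)C(C)(C)C)C1=O | intermediate
30 | as 29 with free CH2OH on C3 | CC(C)=CCC[C@@](C)(C(Br)C(=O)C(C)C)[C@@H](CC=C(C)C)C[C@@]1(CC=C(C)C)C(=O)O[C@@](CC=C(C)C)(CO)C1=O | intermediate
31 | as 29 with the C2 aldehyde on C3 | CC(C)=CCC[C@@](C)(C(Br)C(=O)C(C)C)[C@@H](CC=C(C)C)C[C@@]1(CC=C(C)C)C(=O)O[C@@](CC=C(C)C)(C=O)C1=O | intermediate
32 | samarium enolate at C1 of 31 (not isolated) | CC(C)=CCC[C@@](C)(C=C(O[Sm](I)I)C(C)C)[C@@H](CC=C(C)C)C[C@@]1(CC=C(C)C)C(=O)O[C@@](CC=C(C)C)(C=O)C1=O | intermediate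
33 | target skeleton with C2 as CH(OH) (epimers at C1 and C2) | CC(C)=CCC[C@]1(C)[C@@H](CC=C(C)C)C[C@@]2(CC=C(C)C)C(=O)O[C@@](CC=C(C)C)(C(O)C1C(=O)C(C)C)C2=O | intermediate
34 | CNP0121153.1 | CC(C)=CCC[C@]1(C)[C@@H](CC=C(C)C)C[C@@]2(CC=C(C)C)C(=O)O[C@@](CC=C(C)C)(C(=O)[C@H]1C(=O)C(C)C)C2=O | target

**Step count and risk**

Total steps: 20. Longest linear sequence: 16 steps (steps 1–5, then steps 10–20); the cyclohexanone branch (steps 6–9) joins at step 10.

Steps most likely to fail:

1. Step 15 (key step). The enolised diketone may tie up Sc(OTf)3 as an unreactive chelate, or traces of triflic acid may add the C3 hydroxyl or the enol across a prenyl double bond before the hemiketal fragments. The fallback sets out from 25: NBS (CH2Cl2, −40 °C) should brominate the enolised C1 to give the 2-bromo-1,3-diketone F1. F1 has no enol to bind a metal and offers a bromine-stabilised leaving enol, so the same hemiketal fragmentation, a known deacylative cleavage of 2-halo-1,3-diketones by alcohols, should run at 0 °C with a catalytic amount of MgBr2·OEt2 in MeCN. This delivers bromo ketone 29, where the route is rejoined; step 16 is then not needed.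

2. Step 10. The aldol addition joins two fully substituted carbons through one CH(OH), so reversal to enolate and aldehyde, or migration of the triethylsilyl group to the new alkoxide, may prevail. The fallback sets out from 17: the same CuBr·SMe2-catalysed addition is quenched with TMSCl/Et3N to give the isolable tetrasubstituted silyl enol ether F2. F2 is then combined with 6 in an irreversible Mukaiyama aldol reaction (BF3·OEt2, CH2Cl2, −78 °C, open transition state, same facial preference). Aqueous work-up gives 19, where the route is rejoined.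

3. Step 19. Electron transfer may go to the α-acyloxy ketone of the lactone or to the aldehyde instead of the C–Br bond, or transannular strain may slow ring closure so that simple debromination wins. The fallback sets out from 27 and avoids both the bromide and the reductant: HF·pyridine gives the primary alcohol F3, and Dess–Martin oxidation gives the keto aldehyde F4. n-Bu2BOTf/i-Pr2NEt (CH2Cl2, −78 to 0 °C, high dilution) should then enolise the isopropyl ketone only toward its methylene, and the boron enolate, which does not attack lactones, closes the ring by intramolecular aldol addition. This gives 33, where the route is rejoined; steps 16–19 are replaced.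

**Further compounds**

F1 | step 15 | 25 brominated at C1 (2-bromo-2-isobutyrylcyclohexanone with the free C3 hydroxyl; C1 epimers) | CC(C)=CCC[C@]1(C)[C@@H](CC=C(C)C)C[C@@](CC=C(C)C)(C(=O)C1(Br)C(=O)C(C)C)C(=O)[C@](O)(CC=C(C)C)CO[Si](C)(C)C(C)(C)C
F2 | step 10 | trimethylsilyl enol ether C9(OTMS)=C5(prenyl) of the C5-prenylated ketone | CC(C)=CCC[C@]1(C)[C@@H](CC=C(C)C)CC(CC=C(C)C)=C(O[Si](C)(C)C)C1
F3 | step 19 | 27 with free CH2OH on C3 (no bromine) | CC(C)=CCC[C@@](C)(CC(=O)C(C)C)[C@@H](CC=C(C)C)C[C@@]1(CC=C(C)C)C(=O)O[C@@](CC=C(C)C)(CO)C1=O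
F4 | step 19 | 27 with the C2 aldehyde on C3 (no bromine) | CC(C)=CCC[C@@](C)(CC(=O)C(C)C)[C@@H](CC=C(C)C)C[C@@]1(CC=C(C)C)C(=O)O[C@@](CC=C(C)C)(C=O)C1=O
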